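**Retrosynthetic overview**
1. Target 41 ⇐ its aromatic isomer 40 (prenyl ester): the last bond is C6–CH2(prenyl), made by a Pd-catalysed O-to-C prenyl transfer that dearomatizes the carbocycle, sets C6 and frees the acid.
2. 40 ⇐ 38: the pyranone ring is closed by a Mitsunobu reaction (inversion) on an anti-aldol unit to give the cis-2,3-dimethyl pattern; the phenol used is the one released when prenol opens the lactone of 35.
3. 35 ⇐ aryl iodide 21 + C11 alkylzinc 34 (Negishi coupling); the chain stereocentre comes from a Rh-catalysed asymmetric alkenylation of enoate 24.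
4. 21 ⇐ coumarin 16 (Rh-catalysed asymmetric phenyl addition sets the benzylic centre) ⇐ gold-catalysed hydroarylation of aryl propiolate 15 ⇐ ketone 12, from the tris-MOM arene 5 (resorcinol, Ir C–H borylation/oxidation) and Weinreb amide 10 (Fráter–Seebach).
5. Ring order: benzene ring (bought) → lactone ring (step 10, opened again in step 22) → pyranone ring (step 24) → dearomatization of the carbocycle (step 26).

Assumption: 41 is the enol tautomer written in the SMILES, and commercial silyl-protected materials are counted without their protecting group.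

**Route**

Step 1
Reactants: 1 resorcinol
Product: 2 1,3-bis(methoxymethoxy)benzene
Conditions: MOMCl (2.5 equiv), i-Pr2NEt (3 equiv), CH2Cl2, 0 °C to rt
Reagents that add atoms: chloromethyl methyl ether, COCCl
Why: Standard O-alkylation (MOM protection) of both phenols; no stereocentre.

Step 2
Reactants: 2 1,3-bis(methoxymethoxy)benzene
Product: 4 3,5-bis(methoxymethoxy)phenol, via aryl boronate 3 (not isolated)
Conditions: [Ir(cod)(OMe)]2 (1.5 mol%), dtbpy (3 mol%), B2pin2 (0.6 equiv), THF, 80 °C; then 30% H2O2, aq NaOH, 0 °C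
Reagents that add atoms: hydrogen peroxide, OO
Why: Sterically controlled iridium-catalysed aromatic C–H borylation reaches only C5 (the one C–H not ortho to an OMOM group), and boronate oxidation gives the third ring oxygen.

Step 3
Reactants: 4 3,5-bis(methoxymethoxy)phenol
Product: 5 1,3,5-tris(methoxymethoxy)benzene
Conditions: MOMCl (1.3 equiv), i-Pr2NEt (1.5 equiv), CH2Cl2, 0 °C to rt
Reagents that add atoms: chloromethyl methyl ether, COCCl
Why: O-alkylation gives the symmetric arene whose three C–H positions are equivalent, so the next metalation has no regiochemical issue.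

Step 4
Reactants: 6 methyl (3R)-3-hydroxybutanoate
Product: 8 methyl (2R,3R)-3-hydroxy-2-methylbutanoate, via dilithium alkoxide enolate 7 (not isolated)
Conditions: LiN(i-Pr)2 (2.2 equiv), THF, −78 to −20 °C; MeI, DMPU, −78 to −10 °C; aq NH4Cl
Reagents that add atoms: iodomethane, CI
Why: Fráter–Seebach alkylation, in which the chelated dianion is methylated anti to the C3 alkoxide, gives the (2R,3R) anti isomer with high diastereoselectivity.

Step 5
Reactants: 8 methyl (2R,3R)-3-hydroxy-2-methylbutanoate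
Product: 9 methyl (2R,3R)-3-[(tert-butyldimethylsilyl)oxy]-2-methylbutanoate
Conditions: TBSCl, imidazole, DMF, rt
Reagents that add atoms: tert-butyldimethylsilyl chloride, CC(C)(C)[Si](C)(C)Cl
Why: Silylation of the secondary alcohol blocks it until the Mitsunobu step; both stereocentres are untouched.

Step 6
Reactants: 9 methyl (2R,3R)-3-[(tert-butyldimethylsilyl)oxy]-2-methylbutanoate
Product: 10 (2R,3R)-3-[(tert-butyldimethylsilyl)oxy]-N-methoxy-N,2-dimethylbutanamide
Conditions: MeNH(OMe)·HCl (1.5 equiv), i-PrMgCl (3.0 equiv), THF, −20 to 0 °C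
Reagents that add atoms: N,O-dimethylhydroxylamine hydrochloride, CNOC.Cl
Why: Aminolysis of the ester by the magnesium amide (Weinreb amide formation) is non-enolizing, so C2 keeps its configuration.

Step 7
Reactants: 5 1,3,5-tris(methoxymethoxy)benzene; 10 Weinreb amide
Product: 12 (2R,3R)-3-[(tert-butyldimethylsilyl)oxy]-2-methyl-1-[2,4,6-tris(methoxymethoxy)phenyl]butan-1-one, via aryllithium 11 (not isolated)
Conditions: 5 (1.5 equiv), n-BuLi (1.45 equiv), THF, 0 °C, 1 h; then 10, −78 °C to rt; aq NH4Cl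
Reagents that add atoms: none
Why: Directed ortho-metalation between two OMOM groups followed by acyl substitution on the Weinreb amide (stable chelated tetrahedral intermediate, no over-addition) gives the aryl ketone without touching the side-chain stereocentres.

Step 8
Reactants: 12 aryl ketone
Product: 13 (2R,3R)-3-[(tert-butyldimethylsilyl)oxy]-1-[2-hydroxy-4,6-bis(methoxymethoxy)phenyl]-2-methylbutan-1-one
Conditions: MgBr2·OEt2 (2 equiv), Et2O/toluene, 0 °C to rt
Reagents that add atoms: none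
Why: Chelation-controlled acetal cleavage (magnesium bound to the ketone oxygen and one ortho acetal) removes exactly one of the two equivalent ortho MOM groups; the resulting magnesium phenoxide chelate suppresses a second cleavage, and the para MOM and the silyl ether survive.

Step 9
Reactants: 13 ortho-hydroxyaryl ketone; 14 propiolic acid
Product: 15 2-{(2R,3R)-3-[(tert-butyldimethylsilyl)oxy]-2-methylbutanoyl}-3,5-bis(methoxymethoxy)phenyl prop-2-ynoate
Conditions: DCC (1.2 equiv), CH2Cl2, −20 to 0 °C (no DMAP)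
Reagents that add atoms: none
Why: Carbodiimide esterification of the only free hydroxyl tethers the three-carbon unit to the oxygen that will later become the pyranone oxygen.

Step 10
Reactants: 15 aryl propiolate
Product: 16 8-{(2R,3R)-3-[(tert-butyldimethylsilyl)oxy]-2-methylbutanoyl}-5,7-bis(methoxymethoxy)-2H-chromen-2-one
Conditions: JohnPhosAu(MeCN)SbF6 (3 mol%), 1,2-dichloroethane, rt
Reagents that add atoms: none
Why: Monovalent-gold-catalysed intramolecular 6-endo hydroarylation (a formal aromatic C–H alkenylation) can only reach the free ortho carbon, so the coumarin regiochemistry is fixed by the tether.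

Step 11
Reactants: 17 phenylmagnesium bromide
Product: 19 phenylboronic acid, via dimethyl phenylboronate 18 (not isolated)
Conditions: B(OMe)3 (1.5 equiv), THF, −78 °C to rt; 1 M HCl
Reagents that add atoms: trimethyl borate, COB(OC)OC; water, O
Why: Borylation of the Grignard reagent and hydrolysis is the standard boronic acid synthesis.

Step 12
Reactants: 16 coumarin; 19 phenylboronic acid
Product: 20 (4R)-8-{(2R,3R)-3-[(tert-butyldimethylsilyl)oxy]-2-methylbutanoyl}-5,7-bis(methoxymethoxy)-4-phenyl-3,4-dihydro-2H-chromen-2-one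
Conditions: Rh(acac)(C2H4)2 (3 mol%), (R)-SEGPHOS (3.3 mol%), 19 (5 equiv), 1,4-dioxane/H2O 10:1, 60 °C
Reagents that add atoms: none
Why: Hayashi–Miyaura asymmetric 1,4-addition: the phenyl–rhodium species inserts the coumarin C3=C4 bond on the face selected by (R)-SEGPHOS, giving (4R) in the same sense as the known (R)-4-phenylchroman-2-ones, under neutral conditions that spare ketone, silyl ether and acetals.

Step 13
Reactants: 20 dihydrocoumarin
Product: 21 (4R)-8-{(2R,3R)-3-[(tert-butyldimethylsilyl)oxy]-2-methylbutanoyl}-6-iodo-5,7-bis(methoxymethoxy)-4-phenyl-3,4-dihydro-2H-chromen-2-one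
Conditions: NIS (1.1 equiv), MeCN, 0 °C to rt
Reagents that add atoms: N-iodosuccinimide, O=C1CCC(=O)N1I
Why: Electrophilic aromatic iodination at the single remaining, doubly ortho-oxygenated aromatic C–H.

Step 14
Reactants: 22 methyl acrylate; 23 allyloxy(tert-butyl)dimethylsilane
Product: 24 methyl (2E)-4-[(tert-butyldimethylsilyl)oxy]but-2-enoate
Conditions: Grubbs second-generation catalyst (H2IMes)(PCy3)Cl2Ru=CHPh (2 mol%), 22 (3 equiv), CH2Cl2, 40 °C
Reagents that add atoms: none
Why: Olefin cross-metathesis of a reactive terminal alkene with an acrylate is selective for the cross product and for the E isomer.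

Step 15
Reactants: 24 enoate; 25 (2-methylprop-1-en-1-yl)boronic acid
Product: 26 methyl (3S)-3-({[tert-butyl(dimethyl)silyl]oxy}methyl)-5-methylhex-4-enoate
Conditions: Rh(acac)(C2H4)2 (3 mol%), (R)-BINAP (3.3 mol%), 25 (3 equiv), 1,4-dioxane/H2O 10:1, 100 °C
Reagents that add atoms: none
Why: Hayashi–Miyaura asymmetric conjugate alkenylation sets the side-chain stereocentre as (3S); the sense is assigned by analogy with linear (E)-enones and must be checked on 27 by Mosher analysis (the antipodal ligand is used if it is opposite), and the new centre has no acidic hydrogen so it cannot epimerize later.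

Step 16
Reactants: 26 ester
Product: 27 (3S)-3-({[tert-butyl(dimethyl)silyl]oxy}methyl)-5-methylhex-4-en-1-ol
Conditions: LiAlH4, Et2O, 0 °C
Reagents that add atoms: none
Why: Hydride reduction of the ester to the primary alcohol leaves the silyl ether and alkene intact.

Step 17
Reactants: 27 alcohol
Product: 28 (3S)-3-({[tert-butyl(dimethyl)silyl]oxy}methyl)-5-methylhex-4-en-1-yl 4-methylbenzenesulfonate
Conditions: TsCl, Et3N, DMAP (cat.), CH2Cl2, 0 °C to rt
Reagents that add atoms: 4-toluenesulfonyl chloride, Cc1ccc(cc1)S(=O)(=O)Cl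
Why: Sulfonylation activates the primary alcohol for the copper-catalysed coupling.

Step 18
Reactants: 28 tosylate; 29 isopropenylmagnesium bromide
Product: 30 tert-butyl(dimethyl){[(2S)-5-methyl-2-(2-methylprop-1-en-1-yl)hex-5-en-1-yl]oxy}silane
Conditions: 29 (3 equiv), CuI (10 mol%), THF, −30 to 0 °C
Reagents that add atoms: none
Why: Copper-catalysed Grignard cross-coupling (Kochi type) displaces the primary tosylate at a carbon remote from the stereocentre and completes the C11 skeleton.

Step 19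
Reactants: 30 silyl ether
Product: 31 (2S)-5-methyl-2-(2-methylprop-1-en-1-yl)hex-5-en-1-ol
Conditions: HF·pyridine, THF, 0 °C to rt
Reagents that add atoms: none
Why: Fluoride cleavage of the primary silyl ether does not affect the two alkenes.

Step 20
Reactants: 31 alcohol
Product: 32 (5S)-5-(iodomethyl)-2,7-dimethylocta-1,6-diene
Conditions: I2, PPh3, imidazole, CH2Cl2, 0 °C
Reagents that add atoms: iodine, II
Why: Appel-type iodination of the primary alcohol is neutral and leaves the adjacent stereocentre untouched.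

Step 21
Reactants: 32 C11 iodide; 21 aryl iodide
Product: 35 (4R)-8-{(2R,3R)-3-[(tert-butyldimethylsilyl)oxy]-2-methylbutanoyl}-5,7-bis(methoxymethoxy)-6-[(2R)-5-methyl-2-(2-methylprop-1-en-1-yl)hex-5-en-1-yl]-4-phenyl-3,4-dihydro-2H-chromen-2-one, via alkyllithium 33 (not isolated), via alkylzinc chloride 34 (not isolated)
Conditions: 32 (1.5 equiv), t-BuLi (3.0 equiv), Et2O, −78 °C; ZnCl2 (1.6 equiv) in THF, −78 °C to rt; then 21 (1.0 equiv), Pd(OAc)2 (5 mol%), SPhos (10 mol%), THF/NMP, 50 °C
Reagents that add atoms: none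
Why: Iodine–lithium exchange at −78 °C (polar, too cold for cyclization onto the alkenes), transmetalation to zinc and Negishi sp3–sp2 coupling with a bulky biarylphosphine join the fragments without base, so the ketone α-centre, the lactone and the silyl ether survive.

Step 22
Reactants: 35 lactone; 36 3-methylbut-2-en-1-ol
Product: 37 3-methylbut-2-en-1-yl (3R)-3-[3-{(2R,3R)-3-[(tert-butyldimethylsilyl)oxy]-2-methylbutanoyl}-2-hydroxy-4,6-bis(methoxymethoxy)-5-[(2R)-5-methyl-2-(2-methylprop-1-en-1-yl)hex-5-en-1-yl]phenyl]-3-phenylpropanoate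
Conditions: 36 (3 equiv), LiN(SiMe3)2 (1.2 equiv), THF, −40 to 0 °C; AcOH
Reagents that add atoms: none
Why: Alkoxide transesterification opens the aryl lactone irreversibly (the phenoxide released is chelated to the ortho ketone), freeing exactly the phenol that must become the pyranone oxygen and installing the prenyl ester used in step 26.

Step 23
Reactants: 37 silyl ether
Product: 38 3-methylbut-2-en-1-yl (3R)-3-[2-hydroxy-3-[(2R,3R)-3-hydroxy-2-methylbutanoyl]-4,6-bis(methoxymethoxy)-5-[(2R)-5-methyl-2-(2-methylprop-1-en-1-yl)hex-5-en-1-yl]phenyl]-3-phenylpropanoate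
Conditions: HF·pyridine, THF/pyridine, 0 °C to rt
Reagents that add atoms: none
Why: Buffered fluoride removes the secondary silyl ether without base, so the β-hydroxy ketone neither eliminates nor epimerizes.

Step 24
Reactants: 38 β-hydroxy ketone
Product: 39 3-methylbut-2-en-1-yl (3R)-3-{(2S,3R)-5,7-bis(methoxymethoxy)-2,3-dimethyl-6-[(2R)-5-methyl-2-(2-methylprop-1-en-1-yl)hex-5-en-1-yl]-4-oxo-3,4-dihydro-2H-chromen-8-yl}-3-phenylpropanoate
Conditions: PPh3, DIAD, toluene/THF, 0 °C
Reagents that add atoms: none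
Why: Intramolecular Mitsunobu etherification: the chelated phenol displaces the activated carbinol with inversion (3R carbinol becomes 2S) while C3 is untouched, giving the cis-(2S,3R) chromanone, and the other two ring oxygens are MOM-capped so only this ring can form.

Step 25
Reactants: 39 bis-MOM chromanone
Product: 40 3-methylbut-2-en-1-yl (3R)-3-{(2S,3R)-5,7-dihydroxy-2,3-dimethyl-6-[(2R)-5-methyl-2-(2-methylprop-1-en-1-yl)hex-5-en-1-yl]-4-oxo-3,4-dihydro-2H-chromen-8-yl}-3-phenylpropanoate
Conditions: Me3SiOTf (4 equiv), 2,2'-bipyridyl (6 equiv), MeCN, 0 °C; then H2O, rt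
Reagents that add atoms: none
Why: The buffered silyl triflate/bipyridyl cleavage of aromatic MOM ethers is non-protic, so the alkenes, the prenyl ester and the base- and acid-sensitive cis C3 centre are preserved.

Step 26
Reactants: 40 prenyl ester of the aromatic chromanone acid
Product: 41 (3R)-3-[(2S,3R,6S)-4-hydroxy-2,3-dimethyl-6-(3-methylbut-2-en-1-yl)-6-[(2R)-5-methyl-2-(2-methylprop-1-en-1-yl)hex-5-en-1-yl]-5,7-dioxo-3,5,6,7-tetrahydro-2H-chromen-8-yl]-3-phenylpropanoic acid
Conditions: Pd2(dba)3·CHCl3 (2.5 mol%), (S,S)-DACH-phenyl Trost ligand (7.5 mol%), degassed toluene (0.02 M), 0 to 40 °C, no added base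
Reagents that add atoms: none
Why: Proposed new method: a self-relayed deallylative dearomatization in which zerovalent palladium ionizes the prenyl ester to a carboxylate/(η3-prenyl)palladium ion pair, the carboxylate is the only base and deprotonates the C5/C7 hydroxyls, and the phloroglucinolate attacks the unsubstituted allyl terminus through C6; return to carboxylate or phenol oxygen is reversible under palladium whereas C–C formation gives the stabilized β-triketone enol and is not, only one prenyl is available per molecule so over-alkylation is impossible, and the chiral pocket of the ligand (amide N–H contact to the enolate oxygens) is expected to select the C6 face that gives (6S) (to be confirmed on the first run; the antipodal ligand gives the C6 epimer); the closest known chemistry is palladium-catalysed allyl ester cleavage with 1,3-dicarbonyl allyl scavengers and palladium-catalysed asymmetric allylic dearomatization of naphthols and acylphloroglucinols with allyl carbonates.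

**Compound list**

1 | resorcinol | Oc1cccc(O)c1 | starting material
2 | 1,3-bis(methoxymethoxy)benzene | COCOc1cccc(OCOC)c1 | intermediate
3 | 2-[3,5-bis(methoxymethoxy)phenyl]-4,4,5,5-tetramethyl-1,3,2-dioxaborolane | COCOc1cc(OCOC)cc(c1)B1OC(C)(C)C(C)(C)O1 | intermediate (not isolated)
4 | 3,5-bis(methoxymethoxy)phenol | COCOc1cc(O)cc(OCOC)c1 | intermediate
5 | 1,3,5-tris(methoxymethoxy)benzene | COCOc1cc(OCOC)cc(OCOC)c1 | intermediate
6 | methyl (3R)-3-hydroxybutanoate | C[C@@H](O)CC(=O)OC | starting material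
7 | dilithium (3R)-1-methoxybut-1-ene-1,3-diolate | C[C@@H]([O-])C=C([O-])OC.[Li+].[Li+] | intermediate (not isolated)
8 | methyl (2R,3R)-3-hydroxy-2-methylbutanoate | C[C@@H](O)[C@@H](C)C(=O)OC | intermediate
9 | methyl (2R,3R)-3-[(tert-butyldimethylsilyl)oxy]-2-methylbutanoate | C[C@@H](O[Si](C)(C)C(C)(C)C)[C@@H](C)C(=O)OC | intermediate
10 | (2R,3R)-3-[(tert-butyldimethylsilyl)oxy]-N-methoxy-N,2-dimethylbutanamide | C[C@@H](O[Si](C)(C)C(C)(C)C)[C@@H](C)C(=O)N(C)OC | intermediate
11 | [2,4,6-tris(methoxymethoxy)phenyl]lithium | [Li]c1c(OCOC)cc(OCOC)cc1OCOC | intermediate (not isolated)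
12 | (2R,3R)-3-[(tert-butyldimethylsilyl)oxy]-2-methyl-1-[2,4,6-tris(methoxymethoxy)phenyl]butan-1-one | C[C@@H](O[Si](C)(C)C(C)(C)C)[C@@H](C)C(=O)c1c(OCOC)cc(OCOC)cc1OCOC | intermediate
13 | (2R,3R)-3-[(tert-butyldimethylsilyl)oxy]-1-[2-hydroxy-4,6-bis(methoxymethoxy)phenyl]-2-methylbutan-1-one | C[C@@H](O[Si](C)(C)C(C)(C)C)[C@@H](C)C(=O)c1c(O)cc(OCOC)cc1OCOC | intermediate
14 | propiolic acid (prop-2-ynoic acid) | C#CC(=O)O | starting material
15 | 2-{(2R,3R)-3-[(tert-butyldimethylsilyl)oxy]-2-methylbutanoyl}-3,5-bis(methoxymethoxy)phenyl prop-2-ynoate | C[C@@H](O[Si](C)(C)C(C)(C)C)[C@@H](C)C(=O)c1c(OC(=O)C#C)cc(OCOC)cc1OCOC | intermediate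
16 | 8-{(2R,3R)-3-[(tert-butyldimethylsilyl)oxy]-2-methylbutanoyl}-5,7-bis(methoxymethoxy)-2H-chromen-2-one | C[C@@H](O[Si](C)(C)C(C)(C)C)[C@@H](C)C(=O)c1c2OC(=O)C=Cc2c(OCOC)cc1OCOC | intermediate
17 | phenylmagnesium bromide | Br[Mg]c1ccccc1 | starting material
18 | dimethyl phenylboronate | COB(OC)c1ccccc1 | intermediate (not isolated)
19 | phenylboronic acid | OB(O)c1ccccc1 | intermediate
20 | (4R)-8-{(2R,3R)-3-[(tert-butyldimethylsilyl)oxy]-2-methylbutanoyl}-5,7-bis(methoxymethoxy)-4-phenyl-3,4-dihydro-2H-chromen-2-one | C[C@@H](O[Si](C)(C)C(C)(C)C)[C@@H](C)C(=O)c1c2OC(=O)C[C@H](c3ccccc3)c2c(OCOC)cc1OCOC | intermediate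
21 | (4R)-8-{(2R,3R)-3-[(tert-butyldimethylsilyl)oxy]-2-methylbutanoyl}-6-iodo-5,7-bis(methoxymethoxy)-4-phenyl-3,4-dihydro-2H-chromen-2-one | C[C@@H](O[Si](C)(C)C(C)(C)C)[C@@H](C)C(=O)c1c2OC(=O)C[C@H](c3ccccc3)c2c(OCOC)c(I)c1OCOC | intermediate
22 | methyl acrylate | C=CC(=O)OC | starting material
23 | allyloxy(tert-butyl)dimethylsilane (silyl-protected allyl alcohol) | C=CCO[Si](C)(C)C(C)(C)C | starting material
24 | methyl (2E)-4-[(tert-butyldimethylsilyl)oxy]but-2-enoate | COC(=O)/C=C/CO[Si](C)(C)C(C)(C)C | intermediate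
25 | (2-methylprop-1-en-1-yl)boronic acid | CC(C)=CB(O)O | starting material
26 | methyl (3S)-3-({[tert-butyl(dimethyl)silyl]oxy}methyl)-5-methylhex-4-enoate | COC(=O)C[C@H](CO[Si](C)(C)C(C)(C)C)C=C(C)C | intermediate
27 | (3S)-3-({[tert-butyl(dimethyl)silyl]oxy}methyl)-5-methylhex-4-en-1-ol | OCC[C@H](CO[Si](C)(C)C(C)(C)C)C=C(C)C | intermediate
28 | (3S)-3-({[tert-butyl(dimethyl)silyl]oxy}methyl)-5-methylhex-4-en-1-yl 4-methylbenzenesulfonate | Cc1ccc(cc1)S(=O)(=O)OCC[C@H](CO[Si](C)(C)C(C)(C)C)C=C(C)C | intermediate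
29 | isopropenylmagnesium bromide | CC(=C)[Mg]Br | starting material
30 | tert-butyl(dimethyl){[(2S)-5-methyl-2-(2-methylprop-1-en-1-yl)hex-5-en-1-yl]oxy}silane | C=C(C)CC[C@H](CO[Si](C)(C)C(C)(C)C)C=C(C)C | intermediate
31 | (2S)-5-methyl-2-(2-methylprop-1-en-1-yl)hex-5-en-1-ol | C=C(C)CC[C@H](CO)C=C(C)C | intermediate
32 | (5S)-5-(iodomethyl)-2,7-dimethylocta-1,6-diene | C=C(C)CC[C@H](CI)C=C(C)C | intermediate
33 | [(2S)-5-methyl-2-(2-methylprop-1-en-1-yl)hex-5-en-1-yl]lithium | C=C(C)CC[C@H](C[Li])C=C(C)C | intermediate (not isolated)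
34 | chlorido[(2S)-5-methyl-2-(2-methylprop-1-en-1-yl)hex-5-en-1-yl]zinc | C=C(C)CC[C@H](C[Zn]Cl)C=C(C)C | intermediate (not isolated)
35 | (4R)-8-{(2R,3R)-3-[(tert-butyldimethylsilyl)oxy]-2-methylbutanoyl}-5,7-bis(methoxymethoxy)-6-[(2R)-5-methyl-2-(2-methylprop-1-en-1-yl)hex-5-en-1-yl]-4-phenyl-3,4-dihydro-2H-chromen-2-one | C[C@@H](O[Si](C)(C)C(C)(C)C)[C@@H](C)C(=O)c1c2OC(=O)C[C@H](c3ccccc3)c2c(OCOC)c(C[C@@H](CCC(C)=C)C=C(C)C)c1OCOC | intermediate
36 | 3-methylbut-2-en-1-ol (prenol) | CC(C)=CCO | starting material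
37 | 3-methylbut-2-en-1-yl (3R)-3-[3-{(2R,3R)-3-[(tert-butyldimethylsilyl)oxy]-2-methylbutanoyl}-2-hydroxy-4,6-bis(methoxymethoxy)-5-[(2R)-5-methyl-2-(2-methylprop-1-en-1-yl)hex-5-en-1-yl]phenyl]-3-phenylpropanoate | C[C@@H](O[Si](C)(C)C(C)(C)C)[C@@H](C)C(=O)c1c(O)c([C@H](CC(=O)OCC=C(C)C)c2ccccc2)c(OCOC)c(C[C@@H](CCC(C)=C)C=C(C)C)c1OCOC | intermediate
38 | 3-methylbut-2-en-1-yl (3R)-3-[2-hydroxy-3-[(2R,3R)-3-hydroxy-2-methylbutanoyl]-4,6-bis(methoxymethoxy)-5-[(2R)-5-methyl-2-(2-methylprop-1-en-1-yl)hex-5-en-1-yl]phenyl]-3-phenylpropanoate | C[C@@H](O)[C@@H](C)C(=O)c1c(O)c([C@H](CC(=O)OCC=C(C)C)c2ccccc2)c(OCOC)c(C[C@@H](CCC(C)=C)C=C(C)C)c1OCOC | intermediate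
39 | 3-methylbut-2-en-1-yl (3R)-3-{(2S,3R)-5,7-bis(methoxymethoxy)-2,3-dimethyl-6-[(2R)-5-methyl-2-(2-methylprop-1-en-1-yl)hex-5-en-1-yl]-4-oxo-3,4-dihydro-2H-chromen-8-yl}-3-phenylpropanoate | O=C1[C@H](C)[C@H](C)Oc2c([C@H](CC(=O)OCC=C(C)C)c3ccccc3)c(OCOC)c(C[C@@H](CCC(C)=C)C=C(C)C)c(OCOC)c12 | intermediate
40 | 3-methylbut-2-en-1-yl (3R)-3-{(2S,3R)-5,7-dihydroxy-2,3-dimethyl-6-[(2R)-5-methyl-2-(2-methylprop-1-en-1-yl)hex-5-en-1-yl]-4-oxo-3,4-dihydro-2H-chromen-8-yl}-3-phenylpropanoate | O=C1[C@H](C)[C@H](C)Oc2c([C@H](CC(=O)OCC=C(C)C)c3ccccc3)c(O)c(C[C@@H](CCC(C)=C)C=C(C)C)c(O)c12 | intermediate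
41 | (3R)-3-[(2S,3R,6S)-4-hydroxy-2,3-dimethyl-6-(3-methylbut-2-en-1-yl)-6-[(2R)-5-methyl-2-(2-methylprop-1-en-1-yl)hex-5-en-1-yl]-5,7-dioxo-3,5,6,7-tetrahydro-2H-chromen-8-yl]-3-phenylpropanoic acid | C=C(C)CC[C@@H](C=C(C)C)C[C@@]1(CC=C(C)C)C(=O)C2=C(O)[C@H](C)[C@H](C)OC2=C([C@H](CC(=O)O)c2ccccc2)C1=O | target

**Totals**

Total step count: 26.
Longest linear sequence: 15 steps (1, 2, 3, 7, 8, 9, 10, 12, 13, 21, 22, 23, 24, 25, 26; the branch from 6 is equally long), which is 58% of the total.

**Three steps most likely to fail**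

Step 26 (the new step; it may stop at O-prenyl ethers or show poor facial selectivity). The fallback uses known chemistry, sets out from 40 and comes back at 41. Base-mediated dearomative C-prenylation of 40 with prenyl bromide (LiN(SiMe3)2, THF, −78 to 0 °C, the lupulone-type gem-dialkylation of acylphloroglucinols) gives the 3-methylbut-2-en-1-yl ester of 41 F1 as a mixture of C6 epimers, which is separated by preparative HPLC. Pd(PPh3)4 with morpholine in THF then cleaves the prenyl ester of the (6S) epimer to 41.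

Step 12 (coumarins are poor acceptors, and this one is electron-rich and carries a peri OMOM group). The fallback makes the C4–H bond instead of the C4–phenyl bond, sets out from 13 and comes back at 20. Phenylacetylene is carboxylated (n-BuLi, CO2, THF) to 3-phenylprop-2-ynoic acid F2. DCC esterification of 13 with it gives 2-{(2R,3R)-3-[(tert-butyldimethylsilyl)oxy]-2-methylbutanoyl}-3,5-bis(methoxymethoxy)phenyl 3-phenylprop-2-ynoate F3. JohnPhosAu(MeCN)SbF6 closes this to 8-{(2R,3R)-3-[(tert-butyldimethylsilyl)oxy]-2-methylbutanoyl}-5,7-bis(methoxymethoxy)-4-phenyl-2H-chromen-2-one F4. Copper hydride asymmetric 1,4-reduction (Cu(OAc)2·H2O, the DTBM-SEGPHOS enantiomer that gives 4R, (EtO)2MeSiH, t-BuOH, toluene, rt) then gives 20.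

Step 24 (elimination to the enone can compete with ring closure and would erode the cis stereochemistry). The fallback closes the ring by conjugate addition instead of substitution, sets out from 37 and comes back at 39. DBU in toluene at 80 °C eliminates the silanol (E1cB) to give 3-methylbut-2-en-1-yl (3R)-3-[2-hydroxy-3-[(2E)-2-methylbut-2-enoyl]-4,6-bis(methoxymethoxy)-5-[(2R)-5-methyl-2-(2-methylprop-1-en-1-yl)hex-5-en-1-yl]phenyl]-3-phenylpropanoate F5. A cinchona-alkaloid-catalysed intramolecular oxa-Michael addition (quinine or quinidine, whichever gives 2S,3R; chlorobenzene, rt), which in the calanolide series gives the cis-2,3-dimethylchromanone by kinetic protonation, then closes the pyranone ring to 39.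

**Further compounds**

F1 | step 26 | 3-methylbut-2-en-1-yl (3R)-3-[(2S,3R,6S)-4-hydroxy-2,3-dimethyl-6-(3-methylbut-2-en-1-yl)-6-[(2R)-5-methyl-2-(2-methylprop-1-en-1-yl)hex-5-en-1-yl]-5,7-dioxo-3,5,6,7-tetrahydro-2H-chromen-8-yl]-3-phenylpropanoate | C=C(C)CC[C@@H](C=C(C)C)C[C@@]1(CC=C(C)C)C(=O)C2=C(O)[C@H](C)[C@H](C)OC2=C([C@H](CC(=O)OCC=C(C)C)c2ccccc2)C1=O
F2 | step 12 | 3-phenylprop-2-ynoic acid | OC(=O)C#Cc1ccccc1
F3 | step 12 | 2-{(2R,3R)-3-[(tert-butyldimethylsilyl)oxy]-2-methylbutanoyl}-3,5-bis(methoxymethoxy)phenyl 3-phenylprop-2-ynoate | C[C@@H](O[Si](C)(C)C(C)(C)C)[C@@H](C)C(=O)c1c(OC(=O)C#Cc2ccccc2)cc(OCOC)cc1OCOC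
F4 | step 12 | 8-{(2R,3R)-3-[(tert-butyldimethylsilyl)oxy]-2-methylbutanoyl}-5,7-bis(methoxymethoxy)-4-phenyl-2H-chromen-2-one | C[C@@H](O[Si](C)(C)C(C)(C)C)[C@@H](C)C(=O)c1c2OC(=O)C=C(c3ccccc3)c2c(OCOC)cc1OCOC
F5 | step 24 | 3-methylbut-2-en-1-yl (3R)-3-[2-hydroxy-3-[(2E)-2-methylbut-2-enoyl]-4,6-bis(methoxymethoxy)-5-[(2R)-5-methyl-2-(2-methylprop-1-en-1-yl)hex-5-en-1-yl]phenyl]-3-phenylpropanoate | C/C=C(\C)C(=O)c1c(O)c([C@H](CC(=O)OCC=C(C)C)c2ccccc2)c(OCOC)c(C[C@@H](CCC(C)=C)C=C(C)C)c1OCOC
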